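**The vessel.** In the closed, stirred flask, a saturated solution held gas equal to 9.00 % of the charge, less than one exchange takes. So I assumed that gas crossing into solution was the rate-limiting step.

| setting | dusk | flask |
|---|---|---|
| starting complex | 30 mM | 20 mM |
| gas | 1.8 mM (held) | 1.8 mM (held) |
| remark | run made earlier |  |
| time |  | 6.0 min |

dusk run (percent of the starting complex charged): time / s: complex with two exchanged / % = 15.0: 0; 30.0: 0.8; 50.0: 1.5; 60.0: 1.0; 80.0: 3.4; 90.0: 4.9; 120: 7.8

(scatter of a reading: 0.5 percentage points)

- at the start none of the gas is in solution

* how much complex with two exchanged there is at 6.0 min, in percent of the starting complex charged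
* the change that raises the amount of complex with two exchanged at 6.0 min, in percent of the starting complex charged most ("none" if none brings more than 2 percentage points) (violet / teal / none)
* amount of complex with two exchanged at 6.0 min, in percent of the starting complex charged, after violet

- violet: doubling the saturation concentration of gas, all else as stated
- teal: doubling the transfer coefficient of the gas, all else as stated

**What matters.** At 6.0 min the flask stood at 32.4 s on my supply clock, time multiplied by the saturated fraction of the charge. The last dusk reading stood at 7.20 s. Time and saturation lengthen this clock in proportion and a heavier charge shortens it, so the change of charge from 30 mM to 20 mM had to be counted as carefully as the time. I used the reading of 7.8 %, the last of the dusk run, with its scatter of 0.5 percentage points.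

**My number.** I took two equal successive exchanges, with the fraction of complex with two exchanged equal to one minus (one plus s) times exp(−s), and s growing with the clock. That reading gave s of 0.460. The clock then carried s to 2.07, which gave me 61.3 % for the flask.

**The forecast.** The forecast gave 38 %, chose violet, and gave 72 % after violet, holding that “percent yield does not depend on the complex charge”. My number stood higher, and it depended on the charge.

**The result.** The flask gave 56.1 %, 5.2 points below my number, and 67.5 % after violet. Teal gained 16 points and violet 11 points, so the best change was teal.

    starting complex + incoming ligand ⇌ leaving ligand + complex with one exchanged (K = 22.1, k = 31.1 M⁻¹ s⁻¹)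
    complex with one exchanged + incoming ligand ⇌ leaving ligand + complex with two exchanged (K = 580, k = 29.3 M⁻¹ s⁻¹)
    complex with two exchanged + incoming ligand ⇌ leaving ligand + complex with three exchanged (K = 5.70, k = 75.1 M⁻¹ s⁻¹)
    complex with three exchanged + incoming ligand ⇌ leaving ligand + complex with four exchanged (K = 1.50, k = 43.1 M⁻¹ s⁻¹)
    gas ⇌ incoming ligand, rate k5*(csat - [incoming ligand]) (kL = 0.0613 s⁻¹)

**Heavier charge.** The neighbouring flask with 34 mM of starting complex stood at 19.1 s on the clock, which gave s of 1.22 and a reckoned 34.5 %. That flask gave 37.3 %, with 46.6 % of its starting complex left.

All runs stem from a simulated flask on assumed constants, and the scatter is random.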